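**Strategy.** The cyclohexane is disconnected at its two mirror-related ring bonds, C(=CH2)–CH(CH2Ar) and CH2–CH2, which lie on either side of the plane through the C(CH3)2 carbon and the carbinol carbon. Both are forged (as C=C) in one Knoevenagel–aldol cyclocondensation of 2,2-dimethylpropanedial with benzyl acetoacetate, giving an achiral 4,4-dimethylcyclohexadienone ester from two open three-carbon pieces. The ester then steers a catalytic enantioselective Mukaiyama–Michael addition that installs the side-chain stereocentre, and leaves in a decarboxylative methylenation. Catalyst-controlled ketone reduction, decarboxylative iodination and a Negishi coupling with protected 6-iodoluteolin complete the synthesis.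

Key step: step 2

Remark: the facial sense of the copper–bis(oxazoline) addition in step 3 is assigned by analogy with alkylidene 1,3-dicarbonyl acceptors; the ligand antipode is taken if it proves opposite.

**Route**

Step 1
Reactants: 1 2,2-dimethylpropane-1,3-diol
Product: 2 2,2-dimethylpropanedial
Conditions: IBX (2.4 equiv), EtOAc, 80 °C; filter; filtrate used at once
Reagents that add atoms: none
Why: Oxidation of both primary alcohols with 2-iodoxybenzoic acid should stop at the dialdehyde, which has no α-hydrogen and so cannot enolise or dehydrate, and which is carried on in solution because it is volatile and hydrates easily.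

Step 2
Reactants: 2 2,2-dimethylpropanedial; 3 benzyl 3-oxobutanoate
Product: 5 benzyl 3,3-dimethyl-6-oxocyclohexa-1,4-diene-1-carboxylate, via alkylidene keto ester 4 (not isolated)
Conditions: piperidine (20 mol%), AcOH (20 mol%), 4 Å molecular sieves, EtOAc/PhMe, 23 → 70 °C
Reagents that add atoms: none
Why: Piperidinium acetate first condenses the doubly activated CH2 of 3 with one formyl group of 2 (Knoevenagel) to the alkylidene keto ester 4, which already holds the bond that becomes C(=CH2)–CH(CH2Ar), and the acetyl group of 4 then adds through its enamine or enol to the second formyl group and the aldol loses water, which makes the bond that becomes the ring CH2–CH2. The closest known reaction type is the tandem Knoevenagel–intramolecular aldol [3+3] cyclocondensation of 1,3-dialdehydes with β-dicarbonyl CH acids. The six-membered ring closes in the aldol event by a 6-(enolendo)-exo-trig addition followed by E1cB dehydration. No stereocentre is created, 5 is achiral, and both ring stereocentres are therefore left to catalyst control in steps 3 and 5. The step needs mono-condensation and the cyclising geometry of 4: the neopentyl-type β-carbon of 4 resists a second Michael addition of 3, the E and Z forms of 4 interconvert by reversible amine addition so that the (2E) isomer with acetyl cis to the formyl-bearing carbon is drained into the ring, and the quaternary carbon rules out aromatisation.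

Step 3
Reactants: 5 benzyl 3,3-dimethyl-6-oxocyclohexa-1,4-diene-1-carboxylate; 6 tert-butyl[(1-methoxyethenyl)oxy]dimethylsilane
Product: 7 benzyl (1RS,6R)-6-(2-methoxy-2-oxoethyl)-5,5-dimethyl-2-oxocyclohex-3-ene-1-carboxylate
Conditions: CuCl2 (10 mol%), AgSbF6 (20 mol%), 2,2'-(propane-2,2-diyl)bis[(4S)-4-tert-butyl-4,5-dihydro-1,3-oxazole] (11 mol%), (CF3)2CHOH (1.5 equiv), CH2Cl2/PhMe, −78 °C
Reagents that add atoms: none
Why: Two-point binding of the keto ester carbonyls to the square-planar divalent copper bis(oxazoline) complex activates only the doubly activated alkene and shields one of its faces, so this enantioselective Mukaiyama–Michael addition, a reaction known for alkylidene 1,3-dicarbonyl acceptors, should set the side-chain stereocentre as (6R).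

Step 4
Reactants: 7 benzyl (1RS,6R)-6-(2-methoxy-2-oxoethyl)-5,5-dimethyl-2-oxocyclohex-3-ene-1-carboxylate
Product: 9 methyl 2-[(1S)-6,6-dimethyl-2-methylidene-3-oxocyclohexyl]acetate, via β-keto acid 8 (not isolated)
Conditions: H2 (1 atm), Pd/C (10 wt%), EtOAc, 0 °C; filter cold; then [CH2=N(CH3)2]I (1.5 equiv), CH2Cl2, 0 → 40 °C
Reagents that add atoms: N,N-dimethylmethyleneiminium iodide, C=[N+](C)C.[I-]
Why: Hydrogenation saturates the ring alkene and hydrogenolyses the benzyl ester, and the β-keto acid is then aminomethylated at its doubly activated carbon and loses CO2 and dimethylamine (decarboxylative Mannich methylenation), which should place the exocyclic methylene regiospecifically next to the stereocentre without touching it (the descriptor changes from R to S only through a change of priorities).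

Step 5
Reactants: 9 methyl 2-[(1S)-6,6-dimethyl-2-methylidene-3-oxocyclohexyl]acetate
Product: 10 methyl 2-[(1S,3S)-3-hydroxy-6,6-dimethyl-2-methylidenecyclohexyl]acetate
Conditions: (R)-2-methyl-CBS-oxazaborolidine (20 mol%), catecholborane (1.5 equiv), PhMe, −78 °C; then MeOH, aq. NaHCO3
Reagents that add atoms: none
Why: In this Corey–Bakshi–Shibata reduction the alkenyl carbon acts as the large group, so the (R)-oxazaborolidine should deliver hydride in a 1,2-manner to give the (S)-carbinol trans to the side chain under catalyst control, while any cis alcohol can close to a bridged lactone and is removed on silica.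

Step 6
Reactants: 10 methyl 2-[(1S,3S)-3-hydroxy-6,6-dimethyl-2-methylidenecyclohexyl]acetate
Product: 11 methyl 2-[(1S,3S)-3-(tert-butyldimethylsilyloxy)-6,6-dimethyl-2-methylidenecyclohexyl]acetate
Conditions: TBSCl (1.3 equiv), imidazole (2.5 equiv), DMF, 23 °C
Reagents that add atoms: tert-butyldimethylsilyl chloride, CC(C)(C)[Si](C)(C)Cl
Why: Standard silylation of the secondary allylic alcohol removes the only acidic proton before the radical and organozinc steps.

Step 7
Reactants: 11 methyl 2-[(1S,3S)-3-(tert-butyldimethylsilyloxy)-6,6-dimethyl-2-methylidenecyclohexyl]acetate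
Product: 12 2-[(1S,3S)-3-(tert-butyldimethylsilyloxy)-6,6-dimethyl-2-methylidenecyclohexyl]acetic acid
Conditions: LiOH·H2O (3 equiv), THF/MeOH/H2O, 23 °C; then 1 M HCl to pH 4
Reagents that add atoms: lithium hydroxide, [Li+].[OH-]
Why: Saponification of the unhindered methyl ester should leave the silyl ether and both ring stereocentres, neither of which is α to a carbonyl, unchanged.

Step 8
Reactants: 12 2-[(1S,3S)-3-(tert-butyldimethylsilyloxy)-6,6-dimethyl-2-methylidenecyclohexyl]acetic acid
Product: 14 tert-butyl{[(1S,3S)-3-(iodomethyl)-4,4-dimethyl-2-methylidenecyclohexyl]oxy}dimethylsilane, via thiohydroxamate ester 13 (not isolated)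
Conditions: N,N'-dicyclohexylcarbodiimide, 1-hydroxypyridine-2(1H)-thione, CH2Cl2, 0 → 23 °C, dark; then CHI3 (3 equiv), PhH, hν (tungsten lamp), 25 °C
Reagents that add atoms: iodoform, IC(I)I
Why: In this Barton decarboxylative iodination the thiohydroxamate ester fragments under light to a primary alkyl radical, which should take iodine from iodoform faster than it can attack the nearby 1,1-disubstituted alkene (only three- or four-membered closures are open to it).

Step 9
Reactants: 15 luteolin
Product: 16 2-[3,4-bis(methoxymethoxy)phenyl]-5-hydroxy-7-(methoxymethoxy)-4H-chromen-4-one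
Conditions: MOMCl (3.3 equiv), i-Pr2NEt (4 equiv), CH2Cl2/DMF, 0 → 23 °C
Reagents that add atoms: chloromethyl methyl ether, COCCl
Why: The 5-hydroxyl is hydrogen-bonded to the C4 carbonyl and is the least reactive phenol, so three equivalents of the chloride should alkylate only the 7-, 3'- and 4'-hydroxyls.

Step 10
Reactants: 16 2-[3,4-bis(methoxymethoxy)phenyl]-5-hydroxy-7-(methoxymethoxy)-4H-chromen-4-one
Product: 17 2-[3,4-bis(methoxymethoxy)phenyl]-5-hydroxy-6-iodo-7-(methoxymethoxy)-4H-chromen-4-one
Conditions: BnMe3N+ ICl2− (1.1 equiv), CaCO3 (1.5 equiv), CH2Cl2/MeOH, 23 °C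
Reagents that add atoms: benzyltrimethylammonium dichloroiodate, C[N+](C)(C)Cc1ccccc1.Cl[I-]Cl
Why: Electrophilic iodination of ring A with the 5-hydroxyl left free is directed to C6, ortho to the chelated phenol and to the 7-alkoxy group, which is the known site for 5-hydroxy-7-alkoxyflavones with this reagent.

Step 11
Reactants: 17 2-[3,4-bis(methoxymethoxy)phenyl]-5-hydroxy-6-iodo-7-(methoxymethoxy)-4H-chromen-4-one
Product: 18 2-[3,4-bis(methoxymethoxy)phenyl]-6-iodo-5,7-bis(methoxymethoxy)-4H-chromen-4-one
Conditions: NaH (1.3 equiv), MOMCl (1.5 equiv), DMF, 0 → 23 °C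
Reagents that add atoms: chloromethyl methyl ether, COCCl
Why: Williamson alkylation of the sodium phenoxide masks the last acidic proton so that the organozinc partner is not quenched in the coupling.

Step 12
Reactants: 14 tert-butyl{[(1S,3S)-3-(iodomethyl)-4,4-dimethyl-2-methylidenecyclohexyl]oxy}dimethylsilane; 18 2-[3,4-bis(methoxymethoxy)phenyl]-6-iodo-5,7-bis(methoxymethoxy)-4H-chromen-4-one
Product: 20 2-[3,4-bis(methoxymethoxy)phenyl]-6-{[(1S,3S)-3-(tert-butyldimethylsilyloxy)-6,6-dimethyl-2-methylidenecyclohexyl]methyl}-5,7-bis(methoxymethoxy)-4H-chromen-4-one, via alkylzinc iodide 19 (not isolated)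
Conditions: Zn dust (activated with BrCH2CH2Br and Me3SiCl), LiCl, THF, 40 °C; then 18, Pd(OAc)2 (5 mol%), SPhos (10 mol%), THF/NMP, 50 °C
Reagents that add atoms: none
Why: Zinc inserts into the primary C–I bond and the alkylzinc iodide, which has no β-leaving group, should couple with the di-ortho-substituted aryl iodide in a Negishi reaction under a palladium/biarylphosphine system suited to hindered aryl halides, with both stereocentres remote from the reacting carbon.

Step 13
Reactants: 20 2-[3,4-bis(methoxymethoxy)phenyl]-6-{[(1S,3S)-3-(tert-butyldimethylsilyloxy)-6,6-dimethyl-2-methylidenecyclohexyl]methyl}-5,7-bis(methoxymethoxy)-4H-chromen-4-one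
Product: 21 2-(3,4-dihydroxyphenyl)-5,7-dihydroxy-6-{[(1S,3S)-3-hydroxy-6,6-dimethyl-2-methylidenecyclohexyl]methyl}-4H-chromen-4-one
Conditions: HCl (1.25 M in MeOH), THF, 0 → 23 °C
Reagents that add atoms: none
Why: Acid-catalysed methanolysis should remove the four methoxymethyl acetals and the silyl ether in one operation, under conditions dilute and cold enough to leave the 1,1-disubstituted alkene and the allylic alcohol unprotonated.

**Compound list**

1 | 2,2-dimethylpropane-1,3-diol | OCC(C)(C)CO | starting material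
2 | 2,2-dimethylpropanedial | O=CC(C)(C)C=O | intermediate
3 | benzyl 3-oxobutanoate | CC(=O)CC(=O)OCc1ccccc1 | starting material
4 | benzyl (2E)-2-acetyl-4,4-dimethyl-5-oxopent-2-enoate | O=CC(C)(C)/C=C(\C(C)=O)C(=O)OCc1ccccc1 | intermediate
5 | benzyl 3,3-dimethyl-6-oxocyclohexa-1,4-diene-1-carboxylate | O=C1C=CC(C)(C)C=C1C(=O)OCc1ccccc1 | intermediate
6 | tert-butyl[(1-methoxyethenyl)oxy]dimethylsilane | C=C(OC)O[Si](C)(C)C(C)(C)C | starting material
7 | benzyl (1RS,6R)-6-(2-methoxy-2-oxoethyl)-5,5-dimethyl-2-oxocyclohex-3-ene-1-carboxylate | COC(=O)C[C@@H]1C(C(=O)OCc2ccccc2)C(=O)C=CC1(C)C | intermediate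
8 | (1RS,2R)-2-(2-methoxy-2-oxoethyl)-3,3-dimethyl-6-oxocyclohexane-1-carboxylic acid | COC(=O)C[C@@H]1C(C(=O)O)C(=O)CCC1(C)C | intermediate
9 | methyl 2-[(1S)-6,6-dimethyl-2-methylidene-3-oxocyclohexyl]acetate | COC(=O)C[C@@H]1C(=C)C(=O)CCC1(C)C | intermediate
10 | methyl 2-[(1S,3S)-3-hydroxy-6,6-dimethyl-2-methylidenecyclohexyl]acetate | COC(=O)C[C@@H]1C(=C)[C@@H](O)CCC1(C)C | intermediate
11 | methyl 2-[(1S,3S)-3-(tert-butyldimethylsilyloxy)-6,6-dimethyl-2-methylidenecyclohexyl]acetate | COC(=O)C[C@@H]1C(=C)[C@@H](O[Si](C)(C)C(C)(C)C)CCC1(C)C | intermediate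
12 | 2-[(1S,3S)-3-(tert-butyldimethylsilyloxy)-6,6-dimethyl-2-methylidenecyclohexyl]acetic acid | OC(=O)C[C@@H]1C(=C)[C@@H](O[Si](C)(C)C(C)(C)C)CCC1(C)C | intermediate
13 | 2-sulfanylidenepyridin-1(2H)-yl 2-[(1S,3S)-3-(tert-butyldimethylsilyloxy)-6,6-dimethyl-2-methylidenecyclohexyl]acetate | S=c1ccccn1OC(=O)C[C@@H]1C(=C)[C@@H](O[Si](C)(C)C(C)(C)C)CCC1(C)C | intermediate
14 | tert-butyl{[(1S,3S)-3-(iodomethyl)-4,4-dimethyl-2-methylidenecyclohexyl]oxy}dimethylsilane | IC[C@@H]1C(=C)[C@@H](O[Si](C)(C)C(C)(C)C)CCC1(C)C | intermediate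
15 | luteolin [2-(3,4-dihydroxyphenyl)-5,7-dihydroxy-4H-chromen-4-one] | O=c1cc(-c2ccc(O)c(O)c2)oc2cc(O)cc(O)c12 | starting material
16 | 2-[3,4-bis(methoxymethoxy)phenyl]-5-hydroxy-7-(methoxymethoxy)-4H-chromen-4-one | COCOc1cc(O)c2c(c1)oc(-c1ccc(OCOC)c(OCOC)c1)cc2=O | intermediate
17 | 2-[3,4-bis(methoxymethoxy)phenyl]-5-hydroxy-6-iodo-7-(methoxymethoxy)-4H-chromen-4-one | COCOc1cc2oc(-c3ccc(OCOC)c(OCOC)c3)cc(=O)c2c(O)c1I | intermediate
18 | 2-[3,4-bis(methoxymethoxy)phenyl]-6-iodo-5,7-bis(methoxymethoxy)-4H-chromen-4-one | COCOc1cc2oc(-c3ccc(OCOC)c(OCOC)c3)cc(=O)c2c(OCOC)c1I | intermediate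
19 | {[(1S,3S)-3-(tert-butyldimethylsilyloxy)-6,6-dimethyl-2-methylidenecyclohexyl]methyl}zinc iodide | I[Zn]C[C@@H]1C(=C)[C@@H](O[Si](C)(C)C(C)(C)C)CCC1(C)C | intermediate
20 | 2-[3,4-bis(methoxymethoxy)phenyl]-6-{[(1S,3S)-3-(tert-butyldimethylsilyloxy)-6,6-dimethyl-2-methylidenecyclohexyl]methyl}-5,7-bis(methoxymethoxy)-4H-chromen-4-one | COCOc1cc2oc(-c3ccc(OCOC)c(OCOC)c3)cc(=O)c2c(OCOC)c1C[C@@H]1C(=C)[C@@H](O[Si](C)(C)C(C)(C)C)CCC1(C)C | intermediate
21 | 2-(3,4-dihydroxyphenyl)-5,7-dihydroxy-6-{[(1S,3S)-3-hydroxy-6,6-dimethyl-2-methylidenecyclohexyl]methyl}-4H-chromen-4-one | C=C1[C@@H](Cc2c(O)cc3oc(-c4ccc(O)c(O)c4)cc(=O)c3c2O)C(C)(C)CC[C@@H]1O | target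

**Count**

Total step count: 13. Longest linear sequence: 10 steps (steps 1 to 8, then 12 and 13); steps 9 to 11 make the flavone partner.

**Steps most likely to fail, with fallbacks**

Step 2. The open dialdehyde may be lost by amine-induced deformylation or oligomerisation before the second condensation, or the sequence may stall at the open Knoevenagel stage. The fallback sets out from 2 and 3 and comes back at 5, and still makes both ring bonds in one operation, now under Lewis-acid instead of amine control. Compound 3 would be silylated (Me3SiCl, Et3N) to benzyl 3-(trimethylsilyloxy)but-2-enoate F1 and then (LDA, Me3SiCl, THF, −78 °C) to 1-benzyloxy-1,3-bis(trimethylsilyloxy)buta-1,3-diene F2. With TiCl4 in CH2Cl2 at −78 °C, F2 and 2 would undergo two Mukaiyama aldol additions, the terminal carbon first and then the central carbon in a 6-(enolendo)-exo-trig closure, to give benzyl 2,4-dihydroxy-3,3-dimethyl-6-oxocyclohexane-1-carboxylate F3. Twofold β-elimination (MsCl, Et3N) would return to 5.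

Step 3. Facial discrimination on the flat, cross-conjugated dienone may be poor, or addition may compete at the singly activated alkene. The fallback sets out from 5 and comes back at 10, and obtains the single enantiomer by a stereodivergent reduction instead of an enantioselective addition. The same silyl ketene acetal 6 would be added without chiral ligand (Sc(OTf)3, CH2Cl2, −78 °C) to give racemic benzyl 6-(2-methoxy-2-oxoethyl)-5,5-dimethyl-2-oxocyclohex-3-ene-1-carboxylate F4. The conditions of step 4 would take F4 through racemic 2-(2-methoxy-2-oxoethyl)-3,3-dimethyl-6-oxocyclohexane-1-carboxylic acid F5, not isolated, to racemic methyl 2-(6,6-dimethyl-2-methylidene-3-oxocyclohexyl)acetate F6. The (R)-oxazaborolidine reduction of step 5 makes the new carbinol (S) in both enantiomers, so the (1S)-enone gives 10. The (1R)-enone gives methyl 2-[(1R,3S)-3-hydroxy-6,6-dimethyl-2-methylidenecyclohexyl]acetate F7, not isolated, whose cis groups close to (1S,5R)-6,6-dimethyl-9-methylidene-2-oxabicyclo[3.3.1]nonan-3-one F8, which is separated from 10 by chromatography.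

Step 4. The β-keto acid may lose CO2 before it is aminomethylated, which would erase the regiochemical marker and allow methylenation on the wrong side of the ketone. The fallback sets out from 7 and comes back at 9, and installs the extra carbon before the carboxyl group is removed. Hydroxymethylation of 7 at the keto ester carbon (aqueous CH2O, KHCO3, THF) would give benzyl (6S)-1-(hydroxymethyl)-6-(2-methoxy-2-oxoethyl)-5,5-dimethyl-2-oxocyclohex-3-ene-1-carboxylate F9. Hydrogenation and hydrogenolysis (H2, Pd/C, EtOAc) would give (2S)-1-(hydroxymethyl)-2-(2-methoxy-2-oxoethyl)-3,3-dimethyl-6-oxocyclohexane-1-carboxylic acid F10, not isolated, which decarboxylates on warming to methyl 2-[(1R)-2-(hydroxymethyl)-6,6-dimethyl-3-oxocyclohexyl]acetate F11. Mesylation and E1cB elimination (MsCl, Et3N, CH2Cl2) would return to 9.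

Further compounds
F1 | step 2 | benzyl 3-(trimethylsilyloxy)but-2-enoate | CC(O[Si](C)(C)C)=CC(=O)OCc1ccccc1
F2 | step 2 | 1-benzyloxy-1,3-bis(trimethylsilyloxy)buta-1,3-diene | C=C(O[Si](C)(C)C)C=C(OCc1ccccc1)O[Si](C)(C)C
F3 | step 2 | benzyl 2,4-dihydroxy-3,3-dimethyl-6-oxocyclohexane-1-carboxylate | O=C1CC(O)C(C)(C)C(O)C1C(=O)OCc1ccccc1
F4 | step 3 | racemic benzyl 6-(2-methoxy-2-oxoethyl)-5,5-dimethyl-2-oxocyclohex-3-ene-1-carboxylate | COC(=O)CC1C(C(=O)OCc2ccccc2)C(=O)C=CC1(C)C
F5 | step 3 | racemic 2-(2-methoxy-2-oxoethyl)-3,3-dimethyl-6-oxocyclohexane-1-carboxylic acid | COC(=O)CC1C(C(=O)O)C(=O)CCC1(C)C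
F6 | step 3 | racemic methyl 2-(6,6-dimethyl-2-methylidene-3-oxocyclohexyl)acetate | COC(=O)CC1C(=C)C(=O)CCC1(C)C
F7 | step 3 | methyl 2-[(1R,3S)-3-hydroxy-6,6-dimethyl-2-methylidenecyclohexyl]acetate | COC(=O)C[C@H]1C(=C)[C@@H](O)CCC1(C)C
F8 | step 3 | (1S,5R)-6,6-dimethyl-9-methylidene-2-oxabicyclo[3.3.1]nonan-3-one | O=C1C[C@H]2C(=C)[C@H](CCC2(C)C)O1
F9 | step 4 | benzyl (6S)-1-(hydroxymethyl)-6-(2-methoxy-2-oxoethyl)-5,5-dimethyl-2-oxocyclohex-3-ene-1-carboxylate | COC(=O)C[C@@H]1C(CO)(C(=O)OCc2ccccc2)C(=O)C=CC1(C)C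
F10 | step 4 | (2S)-1-(hydroxymethyl)-2-(2-methoxy-2-oxoethyl)-3,3-dimethyl-6-oxocyclohexane-1-carboxylic acid | COC(=O)C[C@@H]1C(CO)(C(=O)O)C(=O)CCC1(C)C
F11 | step 4 | methyl 2-[(1R)-2-(hydroxymethyl)-6,6-dimethyl-3-oxocyclohexyl]acetate | COC(=O)C[C@@H]1C(CO)C(=O)CCC1(C)C
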